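**Retrosynthetic overview**

1. Numbering as an octahydroazulene: C1 (OAc), C3 (tertiary carbinol with isopropyl), C3a (ring-fusion CH), C4 (aryl ester), C5=C6(Me)–C7(=O) enone, C8, C8a (quaternary, Me). The C4 ester and the phenol come last; the C4–OH/enone array comes from epoxidation and E1cB opening of a 4-ene-7-one.
2. Seven-membered ring (closed last): ring-closing metathesis at C4=C5 between a C3a vinyl group and a 1-methylallyl ketone, itself made by opening a γ-lactone at C7 with a 2-butenyl Grignard reagent.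
3. Five-membered carbocycle (closed second): C3–C3a bond by SmI2 ketyl–olefin cyclisation/β-elimination of an isopropyl ketone onto an allylic benzyl ether, run on the γ-lactone O–C1–C8a–C8–C7(=O) (temporary ring, closed first).
4. Enabling feature: C3 is a tertiary carbinol bearing isopropyl (a latent ketyl) bonded directly to C3a, and the C1 oxygen and C8 are cis on the cyclopentane. Tying them as a γ-lactone forces the C3a substituent onto the convex face and fixes the trans ring fusion before the seven-membered ring exists.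
5. C8a: Eschenmoser–Claisen rearrangement with 1,3-chirality transfer from an allylic alcohol made by proline-catalysed aminoxylation/Wittig olefination; C1: proline aldol.

Key step: step 8

Remark: compounds 17, 19, 20 and 22 are carried as mixtures of epimers at the methyl-bearing carbon next to the ketone, because this centre becomes trigonal in step 12.

**Step 1**
Reactants: 1 3-(benzyloxy)propanal; 2 nitrosobenzene; 3 ethyl 2-(triphenyl-λ5-phosphanylidene)propanoate
Product: 5 ethyl (R,E)-5-(benzyloxy)-2-methyl-4-[(phenylamino)oxy]pent-2-enoate, via alpha-aminoxy aldehyde 4 (not isolated)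
Conditions: 2, D-proline (20 mol %), CHCl3, 0 °C; then 3, CH2Cl2, 0 °C to rt
Reagents that add atoms: nitrosobenzene, O=Nc1ccccc1; ethyl 2-(triphenyl-λ5-phosphanylidene)propanoate, CCOC(=O)C(C)=P(c1ccccc1)(c1ccccc1)c1ccccc1
Why: Proline-catalysed enamine α-aminoxylation should deliver the O–N unit to one enantioface (D-proline giving the S aldehyde), and in situ Wittig olefination with the stabilised ylide should give the E trisubstituted enoate before the sensitive aldehyde can racemise.

**Step 2**
Reactants: 5 ethyl (R,E)-5-(benzyloxy)-2-methyl-4-[(phenylamino)oxy]pent-2-enoate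
Product: 6 ethyl (R,E)-5-(benzyloxy)-4-hydroxy-2-methylpent-2-enoate
Conditions: Zn dust, AcOH, EtOH, rt
Reagents that add atoms: none
Why: Reductive N–O bond cleavage by zinc in acetic acid should unveil the allylic alcohol without touching the enoate, the benzyl ether or the carbinol stereocentre.

**Step 3**
Reactants: 6 ethyl (R,E)-5-(benzyloxy)-4-hydroxy-2-methylpent-2-enoate; 7 1,1-dimethoxy-N,N-dimethylethan-1-amine
Product: 9 ethyl (S,E)-2-[3-(benzyloxy)prop-1-en-1-yl]-4-(dimethylamino)-2-methyl-4-oxobutanoate, via ketene N,O-acetal 8 (not isolated)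
Conditions: 7 (3 equiv), xylenes, 140 °C, MeOH distilled off
Reagents that add atoms: 1,1-dimethoxy-N,N-dimethylethan-1-amine, CC(OC)(OC)N(C)C
Why: Eschenmoser–Claisen rearrangement through a chair transition state with the CH2OBn group equatorial should transfer the carbinol chirality suprafacially to the new quaternary carbon (R carbinol and E enoate giving the S centre) and leave an E alkene.

**Step 4**
Reactants: 9 ethyl (S,E)-2-[3-(benzyloxy)prop-1-en-1-yl]-4-(dimethylamino)-2-methyl-4-oxobutanoate
Product: 10 (S,E)-6-(benzyloxy)-3-(hydroxymethyl)-N,N,3-trimethylhex-4-enamide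
Conditions: LiBH4, MeOH (1 equiv), THF, 0 to 40 °C
Reagents that add atoms: none
Why: Hydride reduction with LiBH4 takes esters but not tertiary amides, so the hindered ethyl ester should be reduced chemoselectively to the neopentyl alcohol.

**Step 5**
Reactants: 10 (S,E)-6-(benzyloxy)-3-(hydroxymethyl)-N,N,3-trimethylhex-4-enamide
Product: 11 (S,E)-6-(benzyloxy)-3-formyl-N,N,3-trimethylhex-4-enamide
Conditions: Dess–Martin periodinane, pyridine, CH2Cl2, 0 °C to rt
Reagents that add atoms: none
Why: Dess–Martin oxidation should give the aldehyde, which has no α-hydrogen and so can neither epimerise nor self-condense.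

**Step 6**
Reactants: 11 (S,E)-6-(benzyloxy)-3-formyl-N,N,3-trimethylhex-4-enamide; 12 3-methylbutan-2-one
Product: 13 (3S,4E)-6-(benzyloxy)-3-[(1R)-1-hydroxy-4-methyl-3-oxopentyl]-N,N,3-trimethylhex-4-enamide
Conditions: 12 (20 vol %), L-proline (30 mol %), DMSO, rt
Reagents that add atoms: 3-methylbutan-2-one, CC(C)C(C)=O
Why: Proline-catalysed direct aldol addition of the methyl-side enamine of 12 to the non-enolisable aldehyde should set the carbinol centre under catalyst control (L-proline giving the R alcohol, as with other tertiary-alkyl aldehydes).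

**Step 7**
Reactants: 13 (3S,4E)-6-(benzyloxy)-3-[(1R)-1-hydroxy-4-methyl-3-oxopentyl]-N,N,3-trimethylhex-4-enamide
Product: 14 (4S,5R)-4-[(E)-3-(benzyloxy)prop-1-en-1-yl]-4-methyl-5-(3-methyl-2-oxobutyl)oxolan-2-one
Conditions: camphorsulfonic acid (1.1 equiv), toluene, 40 °C
Reagents that add atoms: none
Why: Acid-promoted N-to-O acyl transfer of the γ-hydroxy amide (lactonisation, 5-exo-trig) should close the γ-lactone that holds the C1 oxygen and the C8 methylene on one face for the next step.

**Step 8**
Reactants: 14 (4S,5R)-4-[(E)-3-(benzyloxy)prop-1-en-1-yl]-4-methyl-5-(3-methyl-2-oxobutyl)oxolan-2-one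
Product: 15 (3aS,4S,5R,6aR)-4-ethenyl-5-hydroxy-3a-methyl-5-(propan-2-yl)hexahydro-2H-cyclopenta[b]furan-2-one
Conditions: SmI2 (2.5 equiv), HMPA (10 equiv), THF, −20 °C to rt; sat. aq. NH4Cl
Reagents that add atoms: none
Why: SmI2/HMPA reduces the isopropyl ketone to a ketyl radical that adds to the proximal alkene carbon, a second electron turns the resulting secondary radical into an organosamarium, and this expels benzyloxide to leave the vinyl group; the sequence is a ketyl–olefin cyclisation/β-elimination of the kind established for unsaturated ketones carrying an allylic ether or ester. The cyclopentane closes in the 5-exo-trig mode and is necessarily cis-fused to the γ-lactone. At C3a the alkene chain should sit on the convex face of the forming oxabicyclo[3.3.0]octane, away from the lactone ring, which places the vinyl group trans to the lactone bonds and so presets the trans ring fusion. At C3 the samarium-bound oxygen should lie anti to the alkene across the forming bond and on the lactone side, where the ring oxygen can chelate it, which puts the isopropyl group on the convex face. The step needs single-electron reduction of the ketone in preference to the lactone, which is inert to SmI2/HMPA without a protic activator, and cyclisation faster than simple ketyl reduction, which the fully substituted carbon next to the alkene favours.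

**Step 9**
Reactants: 15 (3aS,4S,5R,6aR)-4-ethenyl-5-hydroxy-3a-methyl-5-(propan-2-yl)hexahydro-2H-cyclopenta[b]furan-2-one; 16 but-2-en-1-ylmagnesium chloride
Product: 17 1-[(1S,2R,4R,5S)-5-ethenyl-2,4-dihydroxy-1-methyl-4-(propan-2-yl)cyclopentyl]-3-methylpent-4-en-2-one (both epimers at C3 of the pentenone chain; in equilibrium with its cyclic hemiketal)
Conditions: 16 (2.5 equiv), THF, −78 °C; sat. aq. NH4Cl at −78 °C
Reagents that add atoms: but-2-en-1-ylmagnesium chloride, CC=CC[Mg]Cl
Why: Grignard addition to the lactone should stop after one addition because the magnesium hemiketalate of the cis-fused bicycle persists at −78 °C, and the 2-butenyl reagent reacts through its γ-carbon (allylic transposition) to give the 1-methylallyl ketone, whose new centre is erased in step 12.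

**Step 10**
Reactants: 17 1-[(1S,2R,4R,5S)-5-ethenyl-2,4-dihydroxy-1-methyl-4-(propan-2-yl)cyclopentyl]-3-methylpent-4-en-2-one; 18 acetic anhydride
Product: 19 (1R,2S,3S,4R)-3-ethenyl-4-hydroxy-2-methyl-2-(3-methyl-2-oxopent-4-en-1-yl)-4-(propan-2-yl)cyclopentyl acetate (both epimers at C3 of the side chain)
Conditions: 18, pyridine, DMAP (cat.), CH2Cl2, 0 °C
Reagents that add atoms: acetic anhydride, CC(=O)OC(C)=O
Why: DMAP-catalysed acetylation should take only the secondary hydroxyl of the open hydroxy ketone form, the tertiary carbinol being inert under these conditions, and thereby drain the hemiketal equilibrium.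

**Step 11**
Reactants: 19 (1R,2S,3S,4R)-3-ethenyl-4-hydroxy-2-methyl-2-(3-methyl-2-oxopent-4-en-1-yl)-4-(propan-2-yl)cyclopentyl acetate
Product: 20 (1R,3R,3aS,8aS)-3-hydroxy-6,8a-dimethyl-7-oxo-3-(propan-2-yl)-1,2,3,3a,6,7,8,8a-octahydroazulen-1-yl acetate (both C6 epimers)
Conditions: second-generation Grubbs catalyst (5 mol %), 1,4-benzoquinone (10 mol %), CH2Cl2 (2 mM), 40 °C
Reagents that add atoms: none
Why: Ring-closing metathesis of two monosubstituted alkenes held trans on the cyclopentane should give the trans-fused cycloheptene with loss of ethene, benzoquinone suppressing ruthenium hydride isomerisation of the β,γ-unsaturated ketone.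

**Step 12**
Reactants: 20 (1R,3R,3aS,8aS)-3-hydroxy-6,8a-dimethyl-7-oxo-3-(propan-2-yl)-1,2,3,3a,6,7,8,8a-octahydroazulen-1-yl acetate; 21 3-chloroperoxybenzoic acid
Product: 23 (1R,3R,3aR,4R,8aS)-3,4-dihydroxy-6,8a-dimethyl-7-oxo-3-(propan-2-yl)-1,2,3,3a,4,7,8,8a-octahydroazulen-1-yl acetate, via 4,5-epoxy ketone 22 (not isolated)
Conditions: 21, NaHCO3, CH2Cl2, 0 °C; then Et3N, rt
Reagents that add atoms: 3-chloroperoxybenzoic acid, OOC(=O)c1cccc(Cl)c1
Why: Prilezhaev epoxidation should occur on the face of H-3a and the C3 hydroxyl, opposite the angular methyl and the isopropyl group, and base-induced E1cB opening of the β,γ-epoxy ketone then moves the alkene into conjugation, keeps the C4 oxygen as set by the epoxide and erases the C6 centre.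

**Step 13**
Reactants: 23 (1R,3R,3aR,4R,8aS)-3,4-dihydroxy-6,8a-dimethyl-7-oxo-3-(propan-2-yl)-1,2,3,3a,4,7,8,8a-octahydroazulen-1-yl acetate; 24 4-[(tert-butyldimethylsilyl)oxy]benzoic acid
Product: 25 (1R,3R,3aR,4R,8aS)-1-acetoxy-3-hydroxy-6,8a-dimethyl-7-oxo-3-(propan-2-yl)-1,2,3,3a,4,7,8,8a-octahydroazulen-4-yl 4-[(tert-butyldimethylsilyl)oxy]benzoate
Conditions: 24, EDC·HCl, DMAP, CH2Cl2, rt
Reagents that add atoms: 4-[(tert-butyldimethylsilyl)oxy]benzoic acid, CC(C)(C)[Si](C)(C)Oc1ccc(cc1)C(O)=O
Why: Steglich esterification should acylate only the secondary allylic alcohol with retention at C4, the tertiary carbinol being too hindered to react.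

**Step 14**
Reactants: 25 (1R,3R,3aR,4R,8aS)-1-acetoxy-3-hydroxy-6,8a-dimethyl-7-oxo-3-(propan-2-yl)-1,2,3,3a,4,7,8,8a-octahydroazulen-4-yl 4-[(tert-butyldimethylsilyl)oxy]benzoate
Product: 26 (1R,3R,3aR,4R,8aS)-1-acetoxy-3-hydroxy-6,8a-dimethyl-7-oxo-3-(propan-2-yl)-1,2,3,3a,4,7,8,8a-octahydroazulen-4-yl 4-hydroxybenzoate (CNP0087181.5)
Conditions: HF·pyridine, THF, 0 °C
Reagents that add atoms: none
Why: Fluoride-mediated desilylation of the aryl silyl ether is far faster than any reaction of the alkyl acetate, the benzoate or the enone, so the phenol should be released without touching the rest.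

**Compound list**

1 | 3-(benzyloxy)propanal | O=CCCOCc1ccccc1 | starting material
2 | nitrosobenzene | O=Nc1ccccc1 | starting material
3 | ethyl 2-(triphenyl-λ5-phosphanylidene)propanoate | CCOC(=O)C(C)=P(c1ccccc1)(c1ccccc1)c1ccccc1 | starting material
4 | (S)-3-(benzyloxy)-2-[(phenylamino)oxy]propanal | O=C[C@@H](ONc1ccccc1)COCc1ccccc1 | intermediate
5 | ethyl (R,E)-5-(benzyloxy)-2-methyl-4-[(phenylamino)oxy]pent-2-enoate | CCOC(=O)/C(C)=C/[C@@H](ONc1ccccc1)COCc1ccccc1 | intermediate
6 | ethyl (R,E)-5-(benzyloxy)-4-hydroxy-2-methylpent-2-enoate | CCOC(=O)/C(C)=C/[C@@H](O)COCc1ccccc1 | intermediate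
7 | 1,1-dimethoxy-N,N-dimethylethan-1-amine (N,N-dimethylacetamide dimethyl acetal) | CC(OC)(OC)N(C)C | starting material
8 | ethyl (R,E)-5-(benzyloxy)-4-{[1-(dimethylamino)ethenyl]oxy}-2-methylpent-2-enoate | CCOC(=O)/C(C)=C/[C@@H](OC(=C)N(C)C)COCc1ccccc1 | intermediate
9 | ethyl (S,E)-2-[3-(benzyloxy)prop-1-en-1-yl]-4-(dimethylamino)-2-methyl-4-oxobutanoate | CCOC(=O)[C@@](C)(CC(=O)N(C)C)/C=C/COCc1ccccc1 | intermediate
10 | (S,E)-6-(benzyloxy)-3-(hydroxymethyl)-N,N,3-trimethylhex-4-enamide | OC[C@@](C)(CC(=O)N(C)C)/C=C/COCc1ccccc1 | intermediate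
11 | (S,E)-6-(benzyloxy)-3-formyl-N,N,3-trimethylhex-4-enamide | O=C[C@@](C)(CC(=O)N(C)C)/C=C/COCc1ccccc1 | intermediate
12 | 3-methylbutan-2-one | CC(C)C(C)=O | starting material
13 | (3S,4E)-6-(benzyloxy)-3-[(1R)-1-hydroxy-4-methyl-3-oxopentyl]-N,N,3-trimethylhex-4-enamide | CC(C)C(=O)C[C@@H](O)[C@@](C)(CC(=O)N(C)C)/C=C/COCc1ccccc1 | intermediate
14 | (4S,5R)-4-[(E)-3-(benzyloxy)prop-1-en-1-yl]-4-methyl-5-(3-methyl-2-oxobutyl)oxolan-2-one | CC(C)C(=O)C[C@H]1OC(=O)C[C@@]1(C)/C=C/COCc1ccccc1 | intermediate
15 | (3aS,4S,5R,6aR)-4-ethenyl-5-hydroxy-3a-methyl-5-(propan-2-yl)hexahydro-2H-cyclopenta[b]furan-2-one | C=C[C@@H]1[C@](O)(C(C)C)C[C@H]2OC(=O)C[C@@]12C | intermediate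
16 | but-2-en-1-ylmagnesium chloride | CC=CC[Mg]Cl | starting material
17 | 1-[(1S,2R,4R,5S)-5-ethenyl-2,4-dihydroxy-1-methyl-4-(propan-2-yl)cyclopentyl]-3-methylpent-4-en-2-one, both epimers at the methyl-bearing chain carbon | C=CC(C)C(=O)C[C@]1(C)[C@H](O)C[C@@](O)(C(C)C)[C@H]1C=C | intermediate
18 | acetic anhydride | CC(=O)OC(C)=O | starting material
19 | (1R,2S,3S,4R)-3-ethenyl-4-hydroxy-2-methyl-2-(3-methyl-2-oxopent-4-en-1-yl)-4-(propan-2-yl)cyclopentyl acetate, both epimers at the methyl-bearing chain carbon | C=CC(C)C(=O)C[C@]1(C)[C@H](OC(C)=O)C[C@@](O)(C(C)C)[C@H]1C=C | intermediate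
20 | (1R,3R,3aS,8aS)-3-hydroxy-6,8a-dimethyl-7-oxo-3-(propan-2-yl)-1,2,3,3a,6,7,8,8a-octahydroazulen-1-yl acetate, both C6 epimers | CC(=O)O[C@@H]1C[C@@](O)(C(C)C)[C@H]2C=CC(C)C(=O)C[C@]12C | intermediate
21 | 3-chloroperoxybenzoic acid | OOC(=O)c1cccc(Cl)c1 | starting material
22 | 4,5-epoxide of 20, oxirane oxygen cis to H-3a and to the C3 hydroxyl and trans to the C8a methyl, both C6 epimers | CC(=O)O[C@@H]1C[C@@](O)(C(C)C)[C@H]2[C@@H]3O[C@@H]3C(C)C(=O)C[C@]12C | intermediate
23 | (1R,3R,3aR,4R,8aS)-3,4-dihydroxy-6,8a-dimethyl-7-oxo-3-(propan-2-yl)-1,2,3,3a,4,7,8,8a-octahydroazulen-1-yl acetate | CC(=O)O[C@@H]1C[C@@](O)(C(C)C)[C@H]2[C@H](O)C=C(C)C(=O)C[C@]12C | intermediate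
24 | 4-[(tert-butyldimethylsilyl)oxy]benzoic acid | CC(C)(C)[Si](C)(C)Oc1ccc(cc1)C(O)=O | starting material
25 | (1R,3R,3aR,4R,8aS)-1-acetoxy-3-hydroxy-6,8a-dimethyl-7-oxo-3-(propan-2-yl)-1,2,3,3a,4,7,8,8a-octahydroazulen-4-yl 4-[(tert-butyldimethylsilyl)oxy]benzoate | CC(=O)O[C@@H]1C[C@@](O)(C(C)C)[C@H]2[C@H](OC(=O)c3ccc(O[Si](C)(C)C(C)(C)C)cc3)C=C(C)C(=O)C[C@]12C | intermediate
26 | (1R,3R,3aR,4R,8aS)-1-acetoxy-3-hydroxy-6,8a-dimethyl-7-oxo-3-(propan-2-yl)-1,2,3,3a,4,7,8,8a-octahydroazulen-4-yl 4-hydroxybenzoate | CC(=O)O[C@@H]1C[C@@](O)(C(C)C)[C@H]2[C@H](OC(=O)c3ccc(O)cc3)C=C(C)C(=O)C[C@]12C | target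

**Step count**

Total steps: 14. Longest linear sequence: 14 steps (from 1; all other inputs are purchased).

**Steps most likely to fail**

Step 8. The ketyl may be reduced to the secondary alcohol faster than it adds to the unactivated alkene, or the addition may proceed with poor facial selectivity at C3 and C3a.

Step 9. The hemiketalate may collapse during the addition, so that a second equivalent of the Grignard reagent adds, or the β,γ-unsaturated ketone may slip into conjugation on work-up. The fallback sets out from 15. Aminolysis of the lactone with Me2AlCl and N,O-dimethylhydroxylamine hydrochloride would give 2-[(1S,2R,4R,5S)-5-ethenyl-2,4-dihydroxy-1-methyl-4-(propan-2-yl)cyclopentyl]-N-methoxy-N-methylacetamide F1. Used at once with excess 16 at −78 °C, this amide should stop cleanly at the ketone through its stable magnesium chelate, and the route is rejoined at 17.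

Step 7. Acid-induced dehydration or retro-aldol cleavage of the β-hydroxy ketone may compete with the acyl transfer. The fallback reverses the order of ring formation and sets out from 13. Treatment of 13 itself with SmI2/HMPA, with the samarium held by the free hydroxyl and the amide carbonyl, would effect the ketyl–olefin cyclisation/β-elimination under chelation control. This would give 2-[(1S,2R,4R,5S)-5-ethenyl-2,4-dihydroxy-1-methyl-4-(propan-2-yl)cyclopentyl]-N,N-dimethylacetamide F2, which no longer contains a β-hydroxy ketone. Acid lactonisation of this diol amide then returns to the route at 15.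

**Further compounds**

F1 | step 9 | 2-[(1S,2R,4R,5S)-5-ethenyl-2,4-dihydroxy-1-methyl-4-(propan-2-yl)cyclopentyl]-N-methoxy-N-methylacetamide | C=C[C@@H]1[C@](O)(C(C)C)C[C@@H](O)[C@@]1(C)CC(=O)N(C)OC
F2 | step 7 | 2-[(1S,2R,4R,5S)-5-ethenyl-2,4-dihydroxy-1-methyl-4-(propan-2-yl)cyclopentyl]-N,N-dimethylacetamide | C=C[C@@H]1[C@](O)(C(C)C)C[C@@H](O)[C@@]1(C)CC(=O)N(C)C
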